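The earlier runs and the new flask are calculated for an exercise; scatter was added.

Thursday's flask stands hotter than Saturday's, 80 °C against 55 °C, on the same charge and the same 8.0 h.

all flasks: substrate 0.075 M
- beta: first nucleophile 0.26 M; second nucleophile 0.090 M; temperature 61 °C; run made earlier
- eta: first nucleophile 0.41 M; second nucleophile 0.090 M; temperature 75 °C; run made earlier
- Saturday's: first nucleophile 0.188 M; second nucleophile 0.0900 M; temperature 55 °C; time 8.0 h
- Thursday's: first nucleophile 0.188 M; second nucleophile 0.0900 M; temperature 80 °C; time 8.0 h

beta run (percent of the substrate charged): time / h: target / % = 0.333: 1.3; 1.00: 3.9; 2.00: 7.0; 3.00: 8.9; 4.00: 9.5; 5.00: 10.7; 6.00: 11.0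

eta run (percent of the substrate charged): time / min: target / % = 12.0: 4.1; 20.0: 7.3; 30.0: 8.8; 40.0: 11.9; 60.0: 15.1; 80.0: 16.7; 120: 19.9

(readings scatter by 0.5 percentage points)

1. the flask with the highest amount of target, in percent of the substrate charged ("all alike" if they lie within 1.5 percentage points) (Saturday's / Thursday's / all alike)
2. final target, as a percentage of the substrate charged, in Saturday's
3. final target, as a percentage of the substrate charged, in Thursday's



Target reached half of its last reading after 1.52 h in the beta run and 0.562 h in the eta run. Carried on in the logarithm against temperature, with first nucleophile set aside, these readings give 0.394 h for Thursday's flask and 2.32 h for Saturday's; this rise time is the quantity to carry.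

Saturday's run lasts 3.45 rise times, close to the 3.56 of the eta run, which still climbed from 16.7% to 19.9% over its last interval. So Saturday's flask should end still rising. Thursday's run lasts 20.3, so Thursday's flask should have stopped long before the end. This reckoning gives no height.

The forecast does: Thursday's, with 6% in Saturday's and 15% in Thursday's, on the ground that “Heat therefore favours the target.”

The simulation gives Thursday's, with 7.74% in Saturday's and 14.7% in Thursday's, so the forecast stands within its tolerance.

    2 substrate → self-condensation product (k = 0.163 M⁻¹ min⁻¹, Ea = 62.0 kJ mol⁻¹)
    intermediate → decomposed reagent (k = 0.00898 min⁻¹, Ea = 115 kJ mol⁻¹)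
    substrate → intermediate (k = 0.0180 min⁻¹, Ea = 100 kJ mol⁻¹)
    intermediate → side product (k = 0.00489 min⁻¹, Ea = 117 kJ mol⁻¹)
    second nucleophile + intermediate → other capture product (k = 66.3 M⁻¹ min⁻¹, Ea = 55.0 kJ mol⁻¹)
    intermediate → solvolysis product (k = 6.07 min⁻¹, Ea = 86.0 kJ mol⁻¹)
    first nucleophile + intermediate → target (k = 19.0 M⁻¹ min⁻¹, Ea = 58.0 kJ mol⁻¹)
    (constants at 80 °C)

In Thursday's flask, half of the turnover of the step to solvolysis product was done by 0.482 h, against the carried rise time of 0.394 h and a run of 8.0 h. Ten times the time leaves Thursday's target at 14.7%, while Saturday's target goes from 7.74% to 11.9%. Thursday's target moves by 5 points with first nucleophile at 0.112 M or 0.282 M, the other amounts and the time held, and the forecast's figure for Thursday's would then be off by about that much.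

The neighbour flask, like Thursday's but with 0.75 M of first nucleophile, keeps the temperature and the substrate charge, so the rise time 0.394 h again gives 20.3 rise times and a flask that should have stopped. It ends with 0.00750% of the substrate left and 34.4% of target.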